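(The data stem from a simulated flask with constants of no real substance, noise included.)

Take the share of target at equilibrium with the isomer of the product as the zero of the scale (thermodynamic control), and reckon each set-up by its lead over that zero.

| flask | starting material | second substrate | free catalyst | impurity | remark | time |
|---|---|---|---|---|---|---|
| teal | 0.20 M | 0.10 M | 4 mM | 1.7 mM | run made earlier |  |
| ochre | 0.20 M | 0.050 M | 4 mM | 1.7 mM | run made earlier |  |
| amber | 0.20 M | 0.075 M | 4 mM | 1.7 mM | run made earlier |  |
| violet | 0.20 M | 0.10 M | 6 mM | 1.7 mM | run made earlier |  |
| north-west | 0.20 M | 0.100 M | 4.0 mM | 1.7 mM | a closed flask charged with all of it at once and left for 8.0 h | 8.0 h |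
| south-east | 0.20 M | 0.100 M (fed, over 6.40 h) | 4.0 mM | 1.7 mM | all but second substrate at the start; second substrate goes in evenly over 6.40 h, the run ends at 8.0 h | 8.0 h |
| south | 0.20 M | 0.100 M | 4.0 mM | 1.7 mM | a tube with plug flow, the mixed feed as stated, residence time 8.0 h | 8.0 h |
| east | 0.20 M | 0.100 M | 4.0 mM | 1.7 mM | a single well-mixed tank run continuously and read at steady state, 8.0 h in it on average |  |

- teal (time / h: target / %, isomer of the product / %): 0.667: 29.7, 15.0; 1.50: 43.2, 31.9; 3.00: 51.5, 42.4; 5.00: 53.3, 45.5
- ochre (time / h: target / %, isomer of the product / %): 0.833: 33.6, 19.6; 2.00: 47.4, 37.0; 4.00: 53.4, 44.6; 10.0: 53.7, 45.9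
- amber (time / h: target / %, isomer of the product / %): 1.33: 41.0, 29.0; 3.00: 51.4, 42.5; 6.00: 54.3, 45.9; 10.0: 54.6, 46.0
- violet (time / h: target / %, isomer of the product / %): 0.833: 46.3, 29.5; 2.00: 53.1, 43.1; 4.00: 54.7, 45.3; 10.0: 54.1, 45.2

(each reading ± 0.3 percentage points)

1. the set-up with the highest share of target in all that became target or isomer of the product, at the outlet or at the end ("none" if the first two lie within 2 percentage points) (north-west / south-east / south / east / none)
2. share of target in all that became target or isomer of the product, at the outlet or at the end, north-west
3. share of target in all that became target or isomer of the product, at the outlet or at the end, south-east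
4. share of target in all that became target or isomer of the product, at the outlet or at the end, south
5. share of target in all that became target or isomer of the product, at the outlet or at the end, east

- the stated concentrations are those of everything mixed, before any reaction; amounts are the same in each set-up
- the feed brings no volume worth counting
- the earlier runs were made in a closed, stirred flask

The final readings of ochre, amber and violet pool to a zero of 54.2%. In the teal run at 0.667 h, a fraction 44.7% of the charge had become target or isomer of the product, so, taken as first order, starting material goes at about 0.888 h⁻¹. A closed flask in which starting material goes first order, once its early transient has died away, holds target above the zero by the isomer's equilibrium share times that rate times the fraction of starting material left, over the relaxation rate minus that rate; the teal reading, taken so, gives a relaxation rate of about 5.00 h⁻¹.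

In a well-mixed tank the balance gives the lead, the points of target share above the zero: the isomer's equilibrium share divided by one plus relaxation rate times mean time. For the east tank to be named best, this lead must reach the margin of 2 percentage points, which asks for relaxation rate times mean time to fall to 21.9. The east tank has 40.0 for that multiple, so its lead of 1.1 points is less than the margin. The relaxation time of 0.200 h is far shorter than the 8.0 h of the north-west flask and south tube, and the south-east flask has 8.01 relaxation times after its feed stops. We therefore put those three at the zero, the east tank at 55.3%, and answer none.

The forecast gave 54.2%, 54.3%, 54.2% and 55.3% for north-west, south-east, south and east, and none, saying “The top two lie within 2 points”.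

The flasks give 54.1%, 54.1%, 54.1% and 55.2%, and none.

    target ⇌ isomer of the product (K = 0.850, k = 0.0378 min⁻¹)
    free catalyst + impurity → spent catalyst (k = 4340 L mol⁻¹ min⁻¹)
    2 second substrate → self-condensation product (k = 3.00 L mol⁻¹ min⁻¹)
    catalyst intermediate B → free catalyst + second product (k = 1.61 min⁻¹)
    second substrate + free catalyst ⇌ catalyst intermediate B (K = 5.27 L mol⁻¹, k = 18.2 L mol⁻¹ min⁻¹)
    starting material + free catalyst ⇌ catalyst intermediate A (K = 1.80 L mol⁻¹, k = 7.64 L mol⁻¹ min⁻¹)
    catalyst intermediate A → free catalyst + target (k = 39.4 min⁻¹)

The east tank's share of 55.2% stands near the zero because of the back reaction of isomer of the product to target. Strike that back reaction out and the zero goes to nought, the equilibrium share of isomer of the product becomes one, and the relaxation rate becomes the forward rate, so the lead rule leaves the east tank a target share of 5.22%. That change takes the answer away from none, and the east tank run without the back reaction reads 5.22%.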